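Plan
- Numbering C1 (lactone C=O) to C26. The enabling feature is the skipped triol C7/C9/C11: carbinol C9 lies between two CH2 groups (C8, C10), each leading to an oxygenated carbon, so C9 can serve as an acyl dianion and C8/C10 as the CH2 ends of two terminal epoxides.
- Cuts: C8–C9 and C9–C10 (dithiane linchpin), then the lactone C1–O5 and C2=C3 bonds (acrylate ester, ring-closing metathesis).
- Forward: epoxide A (C10–C26) and epoxide B (C3–C8) are made separately and united in one flask through a 2-silyl-1,3-dithiane. The C9 ketone is then unmasked and reduced, and the dihydropyranone ring is closed last, before global deprotection.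
- Stereochemistry: C15 from (S)-epichlorohydrin; C11 by hydrolytic kinetic resolution; C5 and C7 from a purchasable syn chloro-diol acetonide; C9 by O7-directed 1,3-syn reduction.

Key step: step 11

Remark: TBS = tert-butyldimethylsilyl, PMB = 4-methoxybenzyl; compounds 1, 2, 5, 10 (a statin side-chain building block) and 16 are taken to be purchasable; positions in the text use the target numbering C1–C26.

Step 1
Reactants: 1 (S)-epichlorohydrin; 2 decylmagnesium bromide
Product: 3 (2S)-1-chlorotridecan-2-ol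
Conditions: 2 (1.2 equiv), CuI (10 mol%), THF, −40 to −20 °C; 1 M aq HCl
Reagents that add atoms: none
Why: Copper-catalysed Grignard opening of the oxirane at its CH2 carbon is faster than chloride displacement, so the stereocentre of 1 (future C15) is carried over untouched.

Step 2
Reactants: 3 (2S)-1-chlorotridecan-2-ol
Product: 4 (2S)-2-undecyloxirane
Conditions: NaOH (powdered), Et2O, rt
Reagents that add atoms: none
Why: Intramolecular Williamson etherification (3-exo-tet closure of the chlorohydrin alkoxide) builds the new oxirane at the former CH2Cl carbon without breaking a bond at the stereocentre.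

Step 3
Reactants: 4 (2S)-2-undecyloxirane; 5 but-3-en-1-ylmagnesium bromide
Product: 6 (6S)-heptadec-1-en-6-ol
Conditions: 5 (1.5 equiv), CuI (10 mol%), THF, −30 to 0 °C; 1 M aq HCl
Reagents that add atoms: none
Why: Copper-catalysed Grignard opening of a monosubstituted epoxide occurs at the CH2 terminus, adding C10–C13 and leaving C15 (S) intact.

Step 4
Reactants: 6 (6S)-heptadec-1-en-6-ol
Product: 7 tert-butyl{[(6S)-heptadec-1-en-6-yl]oxy}dimethylsilane
Conditions: TBSCl, imidazole, DMF, rt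
Reagents that add atoms: tert-butyldimethylsilyl chloride, CC(C)(C)[Si](C)(C)Cl
Why: Imidazole-mediated silylation of the secondary alcohol masks O15 against the cobalt Lewis acid and the organolithium chemistry that follow.

Step 5
Reactants: 7 tert-butyl{[(6S)-heptadec-1-en-6-yl]oxy}dimethylsilane
Product: 8 tert-butyldimethyl{[(4S)-1-(oxiran-2-yl)pentadecan-4-yl]oxy}silane (both configurations at the oxirane carbon)
Conditions: mCPBA, CH2Cl2, 0 °C to rt
Reagents that add atoms: 3-chloroperoxybenzoic acid, OOC(=O)c1cccc(Cl)c1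
Why: Prilezhaev epoxidation of the only alkene; the remote C15 centre exerts no control, so both C11 epimers should form in similar amounts.

Step 6
Reactants: 8 tert-butyldimethyl{[(4S)-1-(oxiran-2-yl)pentadecan-4-yl]oxy}silane (epimer mixture)
Product: 9 epoxide A, tert-butyldimethyl{[(4S)-1-[(2R)-oxiran-2-yl]pentadecan-4-yl]oxy}silane
Conditions: (R,R)-(salen)Co(OAc) (trivalent cobalt; salen = N,N'-bis(3,5-di-tert-butylsalicylidene)cyclohexane-1,2-diaminate; 0.5 mol%), H2O (0.55 equiv), THF, 0 °C to rt; chromatography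
Reagents that add atoms: none
Why: Jacobsen hydrolytic kinetic resolution, in which the chiral cobalt complex (the enantiomer that hydrolyses (S)-configured alkyl oxiranes) converts the (2S) epimer into a polar diol and leaves the (2R)-epoxide, so C11 is set by catalyst control.

Step 7
Reactants: 10 tert-butyl 2-[(4R,6S)-6-(chloromethyl)-2,2-dimethyl-1,3-dioxan-4-yl]acetate
Product: 11 2-[(4R,6S)-6-(chloromethyl)-2,2-dimethyl-1,3-dioxan-4-yl]acetaldehyde
Conditions: i-Bu2AlH (1.1 equiv), CH2Cl2, −78 °C; aq KNaC4H4O6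
Reagents that add atoms: none
Why: Partial ester reduction with i-Bu2AlH stops at the aldehyde because the tetrahedral aluminium hemiacetal persists at −78 °C until work-up.

Step 8
Reactants: 11 2-[(4R,6S)-6-(chloromethyl)-2,2-dimethyl-1,3-dioxan-4-yl]acetaldehyde
Product: 12 (4S,6S)-4-(chloromethyl)-2,2-dimethyl-6-(prop-2-en-1-yl)-1,3-dioxane
Conditions: Ph3PCH3Br, KN(SiMe3)2, THF, 0 °C; then 11, −78 to 0 °C
Reagents that add atoms: methyltriphenylphosphonium bromide, C[P+](c1ccccc1)(c1ccccc1)c1ccccc1.[Br-]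
Why: Wittig methylenation with a non-stabilised ylide at low temperature turns the aldehyde into the terminal alkene (C3 plus a sacrificial CH2) without β-elimination of the acetal oxygen.

Step 9
Reactants: 12 (4S,6S)-4-(chloromethyl)-2,2-dimethyl-6-(prop-2-en-1-yl)-1,3-dioxane
Product: 13 (2S,4S)-1-chlorohept-6-ene-2,4-diol
Conditions: 1 M aq HCl, THF, rt
Reagents that add atoms: none
Why: Acid-catalysed acetal hydrolysis frees the syn-1,3-diol, while the primary chloride and the alkene are inert.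

Step 10
Reactants: 13 (2S,4S)-1-chlorohept-6-ene-2,4-diol
Product: 15 epoxide B (2S)-2-{(2S)-2-[(4-methoxyphenyl)methoxy]pent-4-en-1-yl}oxirane, via sodium epoxy alkoxide 14 (not isolated)
Conditions: NaH (2.2 equiv), THF, 0 °C to rt; then 4-MeOC6H4CH2Cl, Bu4NI (cat.), DMF, 0 °C to rt
Reagents that add atoms: 4-methoxybenzyl chloride, COc1ccc(CCl)cc1
Why: The O7 alkoxide next to CH2Cl closes the oxirane by 3-exo-tet Williamson displacement far faster than O5 can form an oxetane, leaving O5 as the only alkoxide for Williamson benzylation in the same flask, with no bond to C5 or C7 broken.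

Step 11
Reactants: 16 tert-butyl(1,3-dithian-2-yl)dimethylsilane; 9 epoxide A; 15 epoxide B
Product: 20 (2S,4S)-1-{2-[(2R,6S)-2,6-bis(TBSO)heptadecyl]-1,3-dithian-2-yl}-4-(PMBO)hept-6-en-2-ol, via lithio silyl dithiane 17 (not isolated), via lithium alkoxide adduct 18 (not isolated), via Brook-rearranged lithio dithiane 19 (not isolated)
Conditions: t-BuLi (1.0 equiv), Et2O, −78 to −45 °C; 9, Et2O, −78 to −25 °C; then 15, THF/HMPA, −78 °C to rt; aq NH4Cl
Reagents that add atoms: none
Why: t-BuLi lithiates C2 of 16, and carbanion 17 opens oxirane 9 by SN2 attack at its CH2 terminus (C10) to give alkoxide 18, which is inert in Et2O; adding 15 in THF/HMPA then triggers a 1,4-Brook rearrangement (silyl shift from C9 to O11) that regenerates a dithiane carbanion 19 at C9, and this acyl-anion equivalent opens 15 at its CH2 terminus (C8), forging the C8–C9 bond that unites the C9–C26 and C3–C8 halves. The closest known reaction type is the solvent-controlled three-component linchpin coupling of a 2-silyl-1,3-dithiane with two different terminal epoxides (anion relay chemistry). No ring is closed and no new stereocentre is formed: C11 and C7 arrive unchanged from 9 and 15 because both attacks occur at CH2 and no C–O bond at a stereocentre is touched. The step needs attack at the CH2 termini (secured by the monosubstituted oxiranes), strict ordering of the two alkylations (secured because the silyl shift does not occur in Et2O before HMPA is added, so 9 is incorporated once) and tolerance of the silyl ethers, the PMB ether and the terminal alkene (secured by using one equivalent of t-BuLi, all consumed before 15 enters). Polarity reversal at C9 is what lets two electrophilic CH2 carbons (C8, C10) be joined to one carbon, and the relay leaves O11 silylated and O7 free, the differentiation that the later O7-directed reduction of the C9 ketone requires.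

Step 12
Reactants: 20 (2S,4S)-1-{2-[(2R,6S)-2,6-bis(TBSO)heptadecyl]-1,3-dithian-2-yl}-4-(PMBO)hept-6-en-2-ol
Product: 21 (4S,6S,10R,14S)-10,14-bis(TBSO)-6-hydroxy-4-(PMBO)pentacos-1-en-8-one
Conditions: MeI, CaCO3, MeCN/H2O (9:1), 45 °C
Reagents that add atoms: water, O
Why: Alkylative dithioketal hydrolysis (S-methylation, ring opening to a thionium ion, capture by water) releases the C9 ketone under buffered conditions that spare the silyl ethers, the PMB ether and the alkene.

Step 13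
Reactants: 21 (4S,6S,10R,14S)-10,14-bis(TBSO)-6-hydroxy-4-(PMBO)pentacos-1-en-8-one
Product: 22 (4S,6R,8S,10R,14S)-10,14-bis(TBSO)-4-(PMBO)pentacos-1-ene-6,8-diol
Conditions: Et2BOMe, THF/MeOH (4:1), −78 °C; NaBH4, −78 °C; AcOH, then MeOH co-evaporation
Reagents that add atoms: none
Why: Narasaka–Prasad reduction, in which Et2BOMe ties O7 and the C9 carbonyl into a six-membered boron chelate and external hydride adds axially, which should give the 7,9-syn diol and so set C9.

Step 14
Reactants: 22 (4S,6R,8S,10R,14S)-10,14-bis(TBSO)-4-(PMBO)pentacos-1-ene-6,8-diol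
Product: 23 (4S,6S)-4-[(2R,6S)-2,6-bis(TBSO)heptadecyl]-2,2-dimethyl-6-[(2S)-2-(PMBO)pent-4-en-1-yl]-1,3-dioxane
Conditions: Me2C(OMe)2, PPTS (cat.), CH2Cl2, rt
Reagents that add atoms: 2,2-dimethoxypropane, COC(C)(C)OC
Why: Acid-catalysed transacetalisation converts the only free diol into the six-membered syn acetonide (chair with both chains equatorial).

Step 15
Reactants: 23 (4S,6S)-4-[(2R,6S)-2,6-bis(TBSO)heptadecyl]-2,2-dimethyl-6-[(2S)-2-(PMBO)pent-4-en-1-yl]-1,3-dioxane
Product: 24 (2S)-1-{(4S,6S)-6-[(2R,6S)-2,6-bis(TBSO)heptadecyl]-2,2-dimethyl-1,3-dioxan-4-yl}pent-4-en-2-ol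
Conditions: DDQ, CH2Cl2/pH 7 buffer (NaH2PO4/Na2HPO4), 0 °C
Reagents that add atoms: none
Why: Oxidative PMB-ether cleavage by DDQ (benzylic hydride abstraction, hydrolysis of the oxocarbenium ion) frees O5 alone, since silyl ethers, acetonide and terminal alkene do not react.

Step 16
Reactants: 24 (2S)-1-{(4S,6S)-6-[(2R,6S)-2,6-bis(TBSO)heptadecyl]-2,2-dimethyl-1,3-dioxan-4-yl}pent-4-en-2-ol
Product: 25 (2S)-1-{(4R,6S)-6-[(2R,6S)-2,6-bis(TBSO)heptadecyl]-2,2-dimethyl-1,3-dioxan-4-yl}pent-4-en-2-yl prop-2-enoate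
Conditions: CH2=CHCOCl, i-Pr2NEt, DMAP (cat.), CH2Cl2, −78 to 0 °C
Reagents that add atoms: acryloyl chloride, C=CC(=O)Cl
Why: DMAP-catalysed acylation of the single free secondary alcohol with an acid chloride installs the acrylate that supplies C1 and C2.

Step 17
Reactants: 25 (2S)-1-{(4R,6S)-6-[(2R,6S)-2,6-bis(TBSO)heptadecyl]-2,2-dimethyl-1,3-dioxan-4-yl}pent-4-en-2-yl prop-2-enoate
Product: 26 (6S)-6-({(4R,6S)-6-[(2R,6S)-2,6-bis(TBSO)heptadecyl]-2,2-dimethyl-1,3-dioxan-4-yl}methyl)-5,6-dihydro-2H-pyran-2-one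
Conditions: second-generation Grubbs catalyst RuCl2(=CHPh)(H2IMes)(PCy3) (5 mol%), CH2Cl2 (2 mM), 40 °C
Reagents that add atoms: none
Why: Ring-closing olefin metathesis, in which the ruthenium alkylidene loads at the terminal homoallylic alkene and closes onto the acrylate, gives the six-membered unsaturated lactone (cis alkene enforced by the ring) with loss of ethene.

Step 18
Reactants: 26 (6S)-6-({(4R,6S)-6-[(2R,6S)-2,6-bis(TBSO)heptadecyl]-2,2-dimethyl-1,3-dioxan-4-yl}methyl)-5,6-dihydro-2H-pyran-2-one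
Product: 27 (6S)-6-[(2R,4R,6R,10S)-2,4,6,10-tetrahydroxyhenicosyl]-5,6-dihydro-2H-pyran-2-one
Conditions: 48% aq HF, MeCN, 0 °C to rt
Reagents that add atoms: none
Why: Acidic fluoride cleaves both silyl ethers and hydrolyses the acetonide, freeing the four hydroxyls without the basic conditions that would favour conjugate addition to the lactone.

Compound list
1 | (S)-epichlorohydrin, (2S)-2-(chloromethyl)oxirane | ClC[C@@H]1CO1 | starting material
2 | decylmagnesium bromide | CCCCCCCCCC[Mg]Br | starting material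
3 | (2S)-1-chlorotridecan-2-ol | CCCCCCCCCCC[C@H](O)CCl | intermediate
4 | (2S)-2-undecyloxirane | CCCCCCCCCCC[C@H]1CO1 | intermediate
5 | but-3-en-1-ylmagnesium bromide | C=CCC[Mg]Br | starting material
6 | (6S)-heptadec-1-en-6-ol | CCCCCCCCCCC[C@H](O)CCCC=C | intermediate
7 | tert-butyl{[(6S)-heptadec-1-en-6-yl]oxy}dimethylsilane | CCCCCCCCCCC[C@H](O[Si](C)(C)C(C)(C)C)CCCC=C | intermediate
8 | tert-butyldimethyl{[(4S)-1-(oxiran-2-yl)pentadecan-4-yl]oxy}silane, both oxirane epimers | CCCCCCCCCCC[C@H](O[Si](C)(C)C(C)(C)C)CCCC1CO1 | intermediate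
9 | epoxide A, tert-butyldimethyl{[(4S)-1-[(2R)-oxiran-2-yl]pentadecan-4-yl]oxy}silane | CCCCCCCCCCC[C@H](O[Si](C)(C)C(C)(C)C)CCC[C@@H]1CO1 | intermediate
10 | tert-butyl 2-[(4R,6S)-6-(chloromethyl)-2,2-dimethyl-1,3-dioxan-4-yl]acetate | ClC[C@@H]1C[C@H](CC(=O)OC(C)(C)C)OC(C)(C)O1 | starting material
11 | 2-[(4R,6S)-6-(chloromethyl)-2,2-dimethyl-1,3-dioxan-4-yl]acetaldehyde | ClC[C@@H]1C[C@H](CC=O)OC(C)(C)O1 | intermediate
12 | (4S,6S)-4-(chloromethyl)-2,2-dimethyl-6-(prop-2-en-1-yl)-1,3-dioxane | ClC[C@@H]1C[C@H](CC=C)OC(C)(C)O1 | intermediate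
13 | (2S,4S)-1-chlorohept-6-ene-2,4-diol | ClC[C@@H](O)C[C@@H](O)CC=C | intermediate
14 | sodium (2S)-1-[(2S)-oxiran-2-yl]pent-4-en-2-olate (not isolated) | C=CC[C@H]([O-])C[C@H]1CO1.[Na+] | intermediate
15 | epoxide B, (2S)-2-{(2S)-2-[(4-methoxyphenyl)methoxy]pent-4-en-1-yl}oxirane | C=CC[C@H](OCc1ccc(OC)cc1)C[C@H]1CO1 | intermediate
16 | tert-butyl(1,3-dithian-2-yl)dimethylsilane | CC(C)(C)[Si](C)(C)C1SCCCS1 | starting material
17 | tert-butyl(2-lithio-1,3-dithian-2-yl)dimethylsilane (not isolated) | [Li]C1([Si](C)(C)C(C)(C)C)SCCCS1 | intermediate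
18 | lithium (2R,6S)-6-(TBSO)-1-[2-(TBS)-1,3-dithian-2-yl]heptadecan-2-olate (not isolated) | CCCCCCCCCCC[C@H](O[Si](C)(C)C(C)(C)C)CCC[C@@H](O[Li])CC1([Si](C)(C)C(C)(C)C)SCCCS1 | intermediate
19 | 2-[(2R,6S)-2,6-bis(TBSO)heptadecyl]-2-lithio-1,3-dithiane (not isolated) | CCCCCCCCCCC[C@H](O[Si](C)(C)C(C)(C)C)CCC[C@@H](O[Si](C)(C)C(C)(C)C)CC1([Li])SCCCS1 | intermediate
20 | (2S,4S)-1-{2-[(2R,6S)-2,6-bis(TBSO)heptadecyl]-1,3-dithian-2-yl}-4-(PMBO)hept-6-en-2-ol | CCCCCCCCCCC[C@H](O[Si](C)(C)C(C)(C)C)CCC[C@@H](O[Si](C)(C)C(C)(C)C)CC1(SCCCS1)C[C@@H](O)C[C@@H](OCc1ccc(OC)cc1)CC=C | intermediate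
21 | (4S,6S,10R,14S)-10,14-bis(TBSO)-6-hydroxy-4-(PMBO)pentacos-1-en-8-one | CCCCCCCCCCC[C@H](O[Si](C)(C)C(C)(C)C)CCC[C@@H](O[Si](C)(C)C(C)(C)C)CC(=O)C[C@@H](O)C[C@@H](OCc1ccc(OC)cc1)CC=C | intermediate
22 | (4S,6R,8S,10R,14S)-10,14-bis(TBSO)-4-(PMBO)pentacos-1-ene-6,8-diol | CCCCCCCCCCC[C@H](O[Si](C)(C)C(C)(C)C)CCC[C@@H](O[Si](C)(C)C(C)(C)C)C[C@@H](O)C[C@@H](O)C[C@@H](OCc1ccc(OC)cc1)CC=C | intermediate
23 | (4S,6S)-4-[(2R,6S)-2,6-bis(TBSO)heptadecyl]-2,2-dimethyl-6-[(2S)-2-(PMBO)pent-4-en-1-yl]-1,3-dioxane | CCCCCCCCCCC[C@H](O[Si](C)(C)C(C)(C)C)CCC[C@@H](O[Si](C)(C)C(C)(C)C)C[C@@H]1C[C@H](C[C@@H](OCc2ccc(OC)cc2)CC=C)OC(C)(C)O1 | intermediate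
24 | (2S)-1-{(4S,6S)-6-[(2R,6S)-2,6-bis(TBSO)heptadecyl]-2,2-dimethyl-1,3-dioxan-4-yl}pent-4-en-2-ol | CCCCCCCCCCC[C@H](O[Si](C)(C)C(C)(C)C)CCC[C@@H](O[Si](C)(C)C(C)(C)C)C[C@@H]1C[C@H](C[C@@H](O)CC=C)OC(C)(C)O1 | intermediate
25 | (2S)-1-{(4R,6S)-6-[(2R,6S)-2,6-bis(TBSO)heptadecyl]-2,2-dimethyl-1,3-dioxan-4-yl}pent-4-en-2-yl prop-2-enoate | CCCCCCCCCCC[C@H](O[Si](C)(C)C(C)(C)C)CCC[C@@H](O[Si](C)(C)C(C)(C)C)C[C@@H]1C[C@H](C[C@@H](OC(=O)C=C)CC=C)OC(C)(C)O1 | intermediate
26 | (6S)-6-({(4R,6S)-6-[(2R,6S)-2,6-bis(TBSO)heptadecyl]-2,2-dimethyl-1,3-dioxan-4-yl}methyl)-5,6-dihydro-2H-pyran-2-one | CCCCCCCCCCC[C@H](O[Si](C)(C)C(C)(C)C)CCC[C@@H](O[Si](C)(C)C(C)(C)C)C[C@@H]1C[C@H](C[C@@H]2CC=CC(=O)O2)OC(C)(C)O1 | intermediate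
27 | (6S)-6-[(2R,4R,6R,10S)-2,4,6,10-tetrahydroxyhenicosyl]-5,6-dihydro-2H-pyran-2-one | CCCCCCCCCCC[C@H](O)CCC[C@@H](O)C[C@@H](O)C[C@@H](O)C[C@@H]1CC=CC(=O)O1 | target

Total steps: 18. Longest linear sequence: 14 steps (steps 1–6, then 11–18); the epoxide B branch (steps 7–10) joins at step 11.

Steps most likely to fail

Step 11. The silyl migration may occur too early or not at all, and proton transfer may quench carbanion 19, so that one epoxide is incorporated twice or the second alkylation stalls. The fallback separates the two alkylations and drops the silyl relay; it sets out from 9 and returns at 20. Epoxide 9 is opened with 2-lithio-1,3-dithiane (1,3-dithiane, n-BuLi, THF, −20 °C) to give (2R,6S)-6-(TBSO)-1-(1,3-dithian-2-yl)heptadecan-2-ol F1. This is silylated (TBSCl, imidazole, DMF) to 2-[(2R,6S)-2,6-bis(TBSO)heptadecyl]-1,3-dithiane F2. Deprotonation of F2 (t-BuLi, THF/HMPA, −78 °C) forms carbanion 19 directly, and alkylation with 15 returns to 20.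

Step 12. Unmasking may be slow, with concurrent β-elimination or retro-aldol cleavage of the unprotected aldol under the warm alkylating conditions. The fallback unmasks the ketone on a fully protected substrate and releases the directing hydroxyl afterwards; it sets out from 20 and returns at 21. O7 is silylated (Et3SiOTf, 2,6-lutidine, CH2Cl2, −78 °C) to 2-[(2R,6S)-2,6-bis(TBSO)heptadecyl]-2-{(2S,4S)-4-(PMBO)-2-[(triethylsilyl)oxy]hept-6-en-1-yl}-1,3-dithiane F3. The dithiane is then hydrolysed under more forcing conditions (MeI, CaCO3, aq MeCN, 60 °C) to (4S,6S,10R,14S)-10,14-bis(TBSO)-4-(PMBO)-6-[(triethylsilyl)oxy]pentacos-1-en-8-one F4. Selective removal of the triethylsilyl group (PPTS, MeOH, 0 °C) gives 21.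

Step 18. The liberated O7 hydroxyl may add in conjugate fashion to the unsaturated lactone, and translactonisation may occur during the prolonged acid exposure needed to cleave the acetonide. The fallback deprotects before the lactone exists; it sets out from 25 and returns at 27. Acrylate 25 is treated with 48% aq HF in MeCN to give (4S,6R,8R,10R,14S)-6,8,10,14-tetrahydroxypentacos-1-en-4-yl prop-2-enoate F5. Ring-closing metathesis of F5 (second-generation Grubbs catalyst RuCl2(=CHPh)(H2IMes)(PCy3), CH2Cl2, 40 °C, high dilution) then gives 27 under neutral conditions.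

Further compounds
F1 | step 11 | (2R,6S)-6-(TBSO)-1-(1,3-dithian-2-yl)heptadecan-2-ol | CCCCCCCCCCC[C@H](O[Si](C)(C)C(C)(C)C)CCC[C@@H](O)CC1SCCCS1
F2 | step 11 | 2-[(2R,6S)-2,6-bis(TBSO)heptadecyl]-1,3-dithiane | CCCCCCCCCCC[C@H](O[Si](C)(C)C(C)(C)C)CCC[C@@H](O[Si](C)(C)C(C)(C)C)CC1SCCCS1
F3 | step 12 | 2-[(2R,6S)-2,6-bis(TBSO)heptadecyl]-2-{(2S,4S)-4-(PMBO)-2-[(triethylsilyl)oxy]hept-6-en-1-yl}-1,3-dithiane | CCCCCCCCCCC[C@H](O[Si](C)(C)C(C)(C)C)CCC[C@@H](O[Si](C)(C)C(C)(C)C)CC1(SCCCS1)C[C@@H](O[Si](CC)(CC)CC)C[C@@H](OCc1ccc(OC)cc1)CC=C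
F4 | step 12 | (4S,6S,10R,14S)-10,14-bis(TBSO)-4-(PMBO)-6-[(triethylsilyl)oxy]pentacos-1-en-8-one | CCCCCCCCCCC[C@H](O[Si](C)(C)C(C)(C)C)CCC[C@@H](O[Si](C)(C)C(C)(C)C)CC(=O)C[C@@H](O[Si](CC)(CC)CC)C[C@@H](OCc1ccc(OC)cc1)CC=C
F5 | step 18 | (4S,6R,8R,10R,14S)-6,8,10,14-tetrahydroxypentacos-1-en-4-yl prop-2-enoate | CCCCCCCCCCC[C@H](O)CCC[C@@H](O)C[C@@H](O)C[C@@H](O)C[C@@H](OC(=O)C=C)CC=C
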